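The 26-membered lactone (C1–C25 plus the lactone oxygen) is cut at C13–C14, inside the C13–C15 trimethylene bridge, the only methylene groups of the ring, which lies between the C12 methyl stereocentre and the C16 methoxy carbinol. The precursor is an open-chain ester, already joined at C25–O–C1, that ends in a primary bromide at C13 and in a vinyl group (C14=C15) on C16. Chemoselective hydroboration of that vinyl group with 9-BBN and an intramolecular alkyl–alkyl Suzuki–Miyaura coupling in the same flask close the macrocycle in one operation and leave no functional group to remove. Three fragments (C1–C13, C14–C25, C26–C36) supply the two halves.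

Key step: step 34

Remark: (3R,4R)-hexa-1,5-diene-3,4-diol (1), the enantiomer derived from D-mannitol, is taken as a purchasable starting material.
Conventions: locants C1–C36 in the names of larger compounds follow the target (C1 lactone carbonyl, C25 the ring carbon on the lactone oxygen, C26–C36 side chain); TES = triethylsilyl, Ipc = isopinocampheyl. CIP descriptors at C12, C22, C24, C30 and C32 change along the route only because substituent priorities change (Br, Si, CHO); the spatial arrangement is that of the target throughout.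

**C1–C13 acid**

Step 1
Reactants: 1 (3R,4R)-hexa-1,5-diene-3,4-diol
Product: 2 (3R,4R)-3,4-bis(triethylsilyloxy)hexa-1,5-diene
Conditions: TESCl (2.4 equiv), imidazole (5 equiv), DMF, 0 °C to rt
Reagents that add atoms: chlorotriethylsilane, CC[Si](Cl)(CC)CC
Why: Silyl ether formation at both secondary allylic hydroxyls; the C6 and C7 stereocentres come from the chiral pool and are not touched.

Step 2
Reactants: 2 (3R,4R)-3,4-bis(triethylsilyloxy)hexa-1,5-diene
Product: 3 (2E,4R,5R)-4,5-bis(triethylsilyloxy)hepta-2,6-dienal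
Conditions: (E)-crotonaldehyde (1 equiv for 3 equiv of 2), second-generation Hoveyda–Grubbs catalyst RuCl2(H2IMes)(=CH-C6H4-2-OiPr) (3 mol%), CH2Cl2, 40 °C; unreacted 2 recovered
Reagents that add atoms: (E)-but-2-enal, C/C=C/C=O
Why: Olefin cross-metathesis of a terminal alkene with an enal gives the E-enal, and because 2 is C2-symmetric either vinyl group gives the same product while the excess of 2 limits double reaction.

Step 3
Reactants: 3 (2E,4R,5R)-4,5-bis(triethylsilyloxy)hepta-2,6-dienal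
Product: 4 methyl (2E,4E,6R,7R)-6,7-bis(triethylsilyloxy)nona-2,4,8-trienoate
Conditions: Ph3P=CHCO2Me (1.5 equiv), CH2Cl2, rt
Reagents that add atoms: methyl (triphenylphosphoranylidene)acetate, COC(=O)C=P(c1ccccc1)(c1ccccc1)c1ccccc1
Why: Wittig olefination with a stabilised ylide is E-selective and should give the 2E,4E-dienoate.

Step 4
Reactants: 4 methyl (2E,4E,6R,7R)-6,7-bis(triethylsilyloxy)nona-2,4,8-trienoate
Product: 5 methyl (2E,4E,6R,7R,8E)-9-(4,4,5,5-tetramethyl-1,3,2-dioxaborolan-2-yl)-6,7-bis(triethylsilyloxy)nona-2,4,8-trienoate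
Conditions: vinylboronic acid pinacol ester (3 equiv), second-generation Grubbs catalyst RuCl2(H2IMes)(PCy3)(=CHPh) (10 mol%), CH2Cl2, 40 °C
Reagents that add atoms: 4,4,5,5-tetramethyl-2-vinyl-1,3,2-dioxaborolane, C=CB1OC(C)(C)C(C)(C)O1
Why: Olefin cross-metathesis of the remaining terminal alkene with the vinylboronate should give the E-alkenylboronate, the electron-poor dienoate alkenes being far less reactive towards the ruthenium carbene.

Step 5
Reactants: 6 methyl (S)-3-bromo-2-methylpropanoate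
Product: 7 (S)-3-bromo-2-methylpropanal
Conditions: i-Bu2AlH (1.05 equiv), CH2Cl2, −78 °C; MeOH, aq. potassium sodium tartrate; used at once as a cold CH2Cl2 solution
Reagents that add atoms: none
Why: Partial ester reduction stops at the aldehyde because the aluminium hemiacetal survives at −78 °C until the quench; the stereocentre that becomes C12 comes from the chiral pool.

Step 6
Reactants: 7 (S)-3-bromo-2-methylpropanal
Product: 8 (S)-1,1,4-tribromo-3-methylbut-1-ene
Conditions: CBr4 (2 equiv), PPh3 (4 equiv), CH2Cl2, 0 °C (ylide pre-formed), 30 min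
Reagents that add atoms: tetrabromomethane, BrC(Br)(Br)Br
Why: Ramirez dibromo-olefination (first stage of the Corey–Fuchs sequence) with pre-formed Ph3P=CBr2 is non-basic and should spare the β-bromide and the α-stereocentre.

Step 7
Reactants: 5 methyl (2E,4E,6R,7R,8E)-9-(pinacolboryl)-6,7-bis(triethylsilyloxy)nona-2,4,8-trienoate; 8 (S)-1,1,4-tribromo-3-methylbut-1-ene
Product: 9 methyl (2E,4E,6R,7R,8E,10Z,12S)-10,13-dibromo-12-methyl-6,7-bis(triethylsilyloxy)trideca-2,4,8,10-tetraenoate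
Conditions: Pd(PPh3)4 (5 mol%), TlOEt (1.8 equiv), THF/H2O 3:1, rt
Reagents that add atoms: none
Why: Suzuki–Miyaura coupling of a 1,1-dibromoalkene is trans-selective, so only the vinylic bromide trans to the C12 substituent should be replaced, and the primary alkyl bromide does not add to the triphenylphosphine-ligated catalyst.

Step 8
Reactants: 9 methyl (2E,4E,6R,7R,8E,10Z,12S)-10,13-dibromo-12-methyl-6,7-bis(triethylsilyloxy)trideca-2,4,8,10-tetraenoate
Product: 10 methyl (2E,4E,6R,7R,8E,10E,12S)-13-bromo-10,12-dimethyl-6,7-bis(triethylsilyloxy)trideca-2,4,8,10-tetraenoate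
Conditions: Me2Zn (2 equiv), Pd(P(t-Bu)3)2 (5 mol%), THF, 0 °C to rt
Reagents that add atoms: dimethylzinc, C[Zn]C
Why: Negishi methylation of the 2-bromo-1,3-diene with the tri-tert-butylphosphine catalyst is expected to proceed with retention of alkene geometry and so fixes the 10E trisubstituted alkene, while the alkyl bromide and the ester are inert to the zinc reagent.

Step 9
Reactants: 10 methyl (2E,4E,6R,7R,8E,10E,12S)-13-bromo-10,12-dimethyl-6,7-bis(triethylsilyloxy)trideca-2,4,8,10-tetraenoate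
Product: 11 (2E,4E,6R,7R,8E,10E,12S)-13-bromo-10,12-dimethyl-6,7-bis(triethylsilyloxy)trideca-2,4,8,10-tetraenoic acid
Conditions: Me3SnOH (6 equiv), 1,2-dichloroethane, 70 °C; aq. KHSO4 wash
Reagents that add atoms: trimethyltin hydroxide, C[Sn](C)(C)O
Why: Tin hydroxide-mediated ester hydrolysis is mild and weakly nucleophilic, so the TES ethers and the primary bromide should survive.

**C14–C25 aldehyde**

Step 10
Reactants: 12 methyl (R)-3-hydroxy-2-methylpropanoate
Product: 13 methyl (R)-2-methyl-3-(triethylsilyloxy)propanoate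
Conditions: TESCl (1.1 equiv), imidazole (2 equiv), CH2Cl2, 0 °C to rt
Reagents that add atoms: chlorotriethylsilane, CC[Si](Cl)(CC)CC
Why: Silyl ether formation at the primary hydroxyl; the stereocentre that becomes C22 comes from the chiral pool.

Step 11
Reactants: 13 methyl (R)-2-methyl-3-(triethylsilyloxy)propanoate
Product: 14 (R)-2-methyl-3-(triethylsilyloxy)propanal
Conditions: i-Bu2AlH (1.1 equiv), CH2Cl2, −78 °C; MeOH, aq. potassium sodium tartrate; used crude
Reagents that add atoms: none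
Why: Partial ester reduction at −78 °C stops at the aldehyde, which is used without chromatography to avoid epimerisation.

Step 12
Reactants: 15 (R)-4-benzyloxazolidin-2-one
Product: 16 (R)-4-benzyl-3-(2-methoxyacetyl)oxazolidin-2-one
Conditions: methoxyacetyl chloride (1.2 equiv), Et3N (1.5 equiv), DMAP (10 mol%), CH2Cl2, 0 °C to rt
Reagents that add atoms: methoxyacetyl chloride, COCC(=O)Cl
Why: N-acylation of the oxazolidinone by the acid chloride under nucleophilic (DMAP) catalysis.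

Step 13
Reactants: 16 (R)-4-benzyl-3-(2-methoxyacetyl)oxazolidin-2-one; 14 (R)-2-methyl-3-(triethylsilyloxy)propanal
Product: 18 (R)-4-benzyl-3-[(2R,3S,4R)-3-hydroxy-2-methoxy-4-methyl-5-(triethylsilyloxy)pentanoyl]oxazolidin-2-one, via dibutylboron Z-enolate 17 (not isolated)
Conditions: Bu2BOTf (1.2 equiv), Et3N (1.4 equiv), CH2Cl2, −78 to 0 °C; then 14, −78 to 0 °C; pH 7 buffer, MeOH, H2O2, 0 °C
Reagents that add atoms: dibutylboron trifluoromethanesulfonate, CCCCB(CCCC)OS(=O)(=O)C(F)(F)F (boron in intermediate 17 only)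
Why: Evans syn-aldol reaction of the glycolate Z-boron enolate through a Zimmerman–Traxler chair, in which the (R)-benzyl auxiliary sets C24 (R) and C23 (S) and the all-syn relation to the C22 methyl group.

Step 14
Reactants: 18 (R)-4-benzyl-3-[(2R,3S,4R)-3-hydroxy-2-methoxy-4-methyl-5-(triethylsilyloxy)pentanoyl]oxazolidin-2-one
Product: 19 (2R,3S,4R)-3-hydroxy-N,2-dimethoxy-N,4-dimethyl-5-(triethylsilyloxy)pentanamide
Conditions: MeNH(OMe)·HCl (3 equiv), AlMe3 (3 equiv), THF, −20 to 0 °C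
Reagents that add atoms: N,O-dimethylhydroxylamine hydrochloride, CNOC.Cl
Why: Weinreb transamidation by the aluminium amide, assisted by the free β-hydroxyl, removes the auxiliary and masks C25 as a latent aldehyde.

Step 15
Reactants: 19 (2R,3S,4R)-3-hydroxy-N,2-dimethoxy-N,4-dimethyl-5-(triethylsilyloxy)pentanamide
Product: 20 (2R,3S,4R)-N,2-dimethoxy-N,4-dimethyl-3,5-bis(triethylsilyloxy)pentanamide
Conditions: TESOTf (1.3 equiv), 2,6-lutidine (2 equiv), CH2Cl2, −78 °C
Reagents that add atoms: triethylsilyl trifluoromethanesulfonate, CC[Si](CC)(CC)OS(=O)(=O)C(F)(F)F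
Why: Silyl ether formation at the hindered C23 hydroxyl with the reactive silyl triflate.

Step 16
Reactants: 20 (2R,3S,4R)-N,2-dimethoxy-N,4-dimethyl-3,5-bis(triethylsilyloxy)pentanamide
Product: 21 (2R,3S,4S)-N,2-dimethoxy-N,4-dimethyl-5-oxo-3-(triethylsilyloxy)pentanamide
Conditions: (COCl)2 (4 equiv), DMSO (8 equiv), CH2Cl2, −78 to −30 °C; Et3N, −78 to 0 °C
Reagents that add atoms: none
Why: Swern oxidation cleaves and oxidises a primary TES ether directly to the aldehyde while the secondary TES ether and the Weinreb amide survive.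

Step 17
Reactants: 21 (2R,3S,4S)-N,2-dimethoxy-N,4-dimethyl-5-oxo-3-(triethylsilyloxy)pentanamide
Product: 22 (2R,3S,4R,5E)-N,2-dimethoxy-N,4,6-trimethyl-7-oxo-3-(triethylsilyloxy)hept-5-enamide
Conditions: Ph3P=C(Me)CHO (2 equiv), toluene, 80 °C
Reagents that add atoms: 2-(triphenylphosphoranylidene)propanal, CC(C=O)=P(c1ccccc1)(c1ccccc1)c1ccccc1
Why: Wittig olefination with the stabilised formyl ylide should give the E-trisubstituted enal (C20=C21) without epimerising C22.

Step 18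
Reactants: 22 (2R,3S,4R,5E)-N,2-dimethoxy-N,4,6-trimethyl-7-oxo-3-(triethylsilyloxy)hept-5-enamide
Product: 23 (2R,3S,4R,5E,7E)-N,2-dimethoxy-N,4,6-trimethyl-9-oxo-3-(triethylsilyloxy)nona-5,7-dienamide
Conditions: Ph3P=CHCHO (1.3 equiv), toluene, 80 °C
Reagents that add atoms: (triphenylphosphoranylidene)acetaldehyde, O=CC=P(c1ccccc1)(c1ccccc1)c1ccccc1
Why: Wittig two-carbon homologation with the stabilised formyl ylide should give the E,E-dienal (C18=C19).

Step 19
Reactants: 23 (2R,3S,4R,5E,7E)-N,2-dimethoxy-N,4,6-trimethyl-9-oxo-3-(triethylsilyloxy)nona-5,7-dienamide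
Product: 24 (2R,3S,4R,5E,7E,9R,10R)-9-hydroxy-N,2,10-trimethoxy-N,4,6-trimethyl-3-(triethylsilyloxy)dodeca-5,7,11-trienamide
Conditions: allyl methyl ether, s-BuLi, THF, −78 °C; (−)-Ipc2BOMe; BF3·OEt2; then 23, −78 °C; NaOH, H2O2, rt
Reagents that add atoms: 3-methoxyprop-1-ene (allyl methyl ether), C=CCOC
Why: Brown (Z)-γ-methoxyallylboration through a chair transition state gives the syn methoxy alcohol, and the borane derived from (+)-α-pinene adds to the Si face of the aldehyde, setting C17 (R) and C16 (R) together with the C14=C15 vinyl group.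

Step 20
Reactants: 24 (2R,3S,4R,5E,7E,9R,10R)-9-hydroxy-N,2,10-trimethoxy-N,4,6-trimethyl-3-(triethylsilyloxy)dodeca-5,7,11-trienamide
Product: 25 (2R,3S,4R,5E,7E,9R,10R)-N,2,10-trimethoxy-N,4,6-trimethyl-3,9-bis(triethylsilyloxy)dodeca-5,7,11-trienamide
Conditions: TESOTf (1.3 equiv), 2,6-lutidine (2 equiv), CH2Cl2, −78 °C
Reagents that add atoms: triethylsilyl trifluoromethanesulfonate, CC[Si](CC)(CC)OS(=O)(=O)C(F)(F)F
Why: Silyl ether formation at the C17 hydroxyl under non-acidic conditions that spare the diene.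

Step 21
Reactants: 25 (2R,3S,4R,5E,7E,9R,10R)-N,2,10-trimethoxy-N,4,6-trimethyl-3,9-bis(triethylsilyloxy)dodeca-5,7,11-trienamide
Product: 26 (2R,3S,4R,5E,7E,9R,10R)-2,10-dimethoxy-4,6-dimethyl-3,9-bis(triethylsilyloxy)dodeca-5,7,11-trienal
Conditions: i-Bu2AlH (1.5 equiv), THF, −78 °C; aq. potassium sodium tartrate; used at once
Reagents that add atoms: none
Why: Weinreb amide reduction stops at the aldehyde because the chelated tetrahedral intermediate collapses only on work-up; immediate use avoids epimerisation at C24.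

**C26–C36 vinyl iodide**

Step 22
Reactants: 27 butanal
Product: 28 (3S,4S)-3-methoxyhept-1-en-4-ol
Conditions: allyl methyl ether, s-BuLi, THF, −78 °C; (+)-Ipc2BOMe; BF3·OEt2; then 27, −78 °C; NaOH, H2O2, rt
Reagents that add atoms: 3-methoxyprop-1-ene (allyl methyl ether), C=CCOC
Why: Brown (Z)-γ-methoxyallylboration gives the syn methoxy alcohol, and the borane derived from (−)-α-pinene adds to the Re face of butanal, setting C33 and C32.

Step 23
Reactants: 28 (3S,4S)-3-methoxyhept-1-en-4-ol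
Product: 29 triethyl{[(3S,4S)-3-methoxyhept-1-en-4-yl]oxy}silane
Conditions: TESCl (1.2 equiv), imidazole (2.5 equiv), DMF, 0 °C to rt
Reagents that add atoms: chlorotriethylsilane, CC[Si](Cl)(CC)CC
Why: Silyl ether formation at the C33 hydroxyl.

Step 24
Reactants: 29 triethyl{[(3S,4S)-3-methoxyhept-1-en-4-yl]oxy}silane
Product: 31 ethyl (2E,4S,5S)-4-methoxy-2-methyl-5-(triethylsilyloxy)oct-2-enoate, via methoxy aldehyde 30 (not isolated)
Conditions: O3, CH2Cl2, −78 °C; PPh3, −78 °C to rt; then Ph3P=C(Me)CO2Et (1.5 equiv), rt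
Reagents that add atoms: ozone, [O-][O+]=O (aldehyde oxygen of 30 only); ethyl 2-(triphenylphosphoranylidene)propanoate, CCOC(=O)C(C)=P(c1ccccc1)(c1ccccc1)c1ccccc1
Why: Ozonolysis with reductive work-up followed in the same flask by Wittig olefination with the stabilised ylide gives the E-trisubstituted enoate and avoids handling the epimerisable α-methoxy aldehyde.

Step 25
Reactants: 31 ethyl (2E,4S,5S)-4-methoxy-2-methyl-5-(triethylsilyloxy)oct-2-enoate
Product: 32 (2E,4S,5S)-4-methoxy-2-methyl-5-(triethylsilyloxy)oct-2-en-1-ol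
Conditions: i-Bu2AlH (2.5 equiv), CH2Cl2, −78 °C; aq. potassium sodium tartrate
Reagents that add atoms: none
Why: 1,2-Reduction of the enoate by the aluminium hydride gives the allylic alcohol without touching the alkene geometry.

Step 26
Reactants: 32 (2E,4S,5S)-4-methoxy-2-methyl-5-(triethylsilyloxy)oct-2-en-1-ol
Product: 33 [(2R,3R)-3-[(1S,2S)-1-methoxy-2-(triethylsilyloxy)pentyl]-2-methyloxiran-2-yl]methanol
Conditions: Ti(OiPr)4 (20 mol%), D-(−)-diisopropyl tartrate (24 mol%), t-BuOOH (2 equiv), 4 Å molecular sieves, CH2Cl2, −20 °C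
Reagents that add atoms: tert-butyl hydroperoxide, CC(C)(C)OO
Why: Sharpless asymmetric epoxidation under reagent control, the D-(−)-tartrate catalyst giving the (2R,3R)-epoxy alcohol (C30, C31), the series opposite to the (2S,3S) epoxides that L-(+)-tartrate gives from E-allylic alcohols.

Step 27
Reactants: 33 [(2R,3R)-3-[(1S,2S)-1-methoxy-2-(triethylsilyloxy)pentyl]-2-methyloxiran-2-yl]methanol
Product: 34 (2S,3R)-3-[(1S,2S)-1-methoxy-2-(triethylsilyloxy)pentyl]-2-methyloxirane-2-carbaldehyde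
Conditions: Dess–Martin periodinane (1.5 equiv), NaHCO3, CH2Cl2, 0 °C to rt
Reagents that add atoms: none
Why: Dess–Martin oxidation of the primary alcohol gives the epoxy aldehyde, which has no α-hydrogen and cannot epimerise.

Step 28
Reactants: 34 (2S,3R)-3-[(1S,2S)-1-methoxy-2-(triethylsilyloxy)pentyl]-2-methyloxirane-2-carbaldehyde
Product: 35 (S)-1-[(2R,3R)-3-[(1S,2S)-1-methoxy-2-(triethylsilyloxy)pentyl]-2-methyloxiran-2-yl]but-3-en-1-ol
Conditions: (−)-Ipc2BOMe, allylMgBr, Et2O, 0 °C to rt; then 34, −78 °C; ethanolamine work-up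
Reagents that add atoms: allylmagnesium bromide, C=CC[Mg]Br
Why: Brown allylboration under reagent control, the allylborane derived from (+)-α-pinene adding to the Si face of the aldehyde to set C29 (S), with a non-basic work-up that avoids Payne rearrangement.

Step 29
Reactants: 35 (S)-1-[(2R,3R)-3-[(1S,2S)-1-methoxy-2-(triethylsilyloxy)pentyl]-2-methyloxiran-2-yl]but-3-en-1-ol
Product: 36 triethyl{[(S)-1-[(2S,3R)-3-[(1S,2S)-1-methoxy-2-(triethylsilyloxy)pentyl]-2-methyloxiran-2-yl]but-3-en-1-yl]oxy}silane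
Conditions: TESOTf (1.3 equiv), 2,6-lutidine (2.5 equiv), CH2Cl2, −78 °C
Reagents that add atoms: triethylsilyl trifluoromethanesulfonate, CC[Si](CC)(CC)OS(=O)(=O)C(F)(F)F
Why: Silyl ether formation at the hindered C29 hydroxyl at low temperature in the presence of excess base, which protects the epoxide from the Lewis-acidic triflate.

Step 30
Reactants: 36 triethyl{[(S)-1-[(2S,3R)-3-[(1S,2S)-1-methoxy-2-(triethylsilyloxy)pentyl]-2-methyloxiran-2-yl]but-3-en-1-yl]oxy}silane
Product: 37 (S)-3-[(2S,3R)-3-[(1S,2S)-1-methoxy-2-(triethylsilyloxy)pentyl]-2-methyloxiran-2-yl]-3-(triethylsilyloxy)propanal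
Conditions: O3, CH2Cl2, −78 °C; PPh3, −78 °C to rt
Reagents that add atoms: ozone, [O-][O+]=O
Why: Ozonolysis of the only alkene with reductive work-up gives the β-silyloxy aldehyde (C27).

Step 31
Reactants: 37 (S)-3-[(2S,3R)-3-[(1S,2S)-1-methoxy-2-(triethylsilyloxy)pentyl]-2-methyloxiran-2-yl]-3-(triethylsilyloxy)propanal
Product: 38 triethyl{[(S,E)-4-iodo-1-[(2S,3R)-3-[(1S,2S)-1-methoxy-2-(triethylsilyloxy)pentyl]-2-methyloxiran-2-yl]but-3-en-1-yl]oxy}silane
Conditions: CrCl2 (8 equiv), CHI3 (3 equiv), THF/1,4-dioxane 1:6, 0 °C to rt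
Reagents that add atoms: iodoform, IC(I)I
Why: Takai olefination, in which the geminal dichromium species from iodoform adds to the aldehyde and eliminates to the E-alkenyl iodide (C26=C27) without affecting the epoxide.

**Union, ring closure and deprotection**

Step 32
Reactants: 26 C14–C25 aldehyde; 38 C26–C36 E-alkenyl iodide
Product: 39 C14–C36 alcohol (free C25 hydroxyl; 16R,17R,22R,23S,24S,25S,29S,30S,31R,32S,33S; 18E,20E,26E)
Conditions: CrCl2 (6 equiv), NiCl2 (1 mol%), DMSO, rt; 38 (1.5 equiv)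
Reagents that add atoms: none
Why: Nozaki–Hiyama–Kishi coupling, in which the alkenylchromium species adds chemoselectively to the aldehyde and Felkin–Anh attack anti to the C24 methoxy group should favour the 24,25-anti alcohol (C25 S).

Step 33
Reactants: 11 C1–C13 acid; 39 C14–C36 alcohol
Product: 41 C1–C36 seco ester (C13 bromide; C14=C15 vinyl), via mixed anhydride 40 (not isolated)
Conditions: 11 (1.3 equiv), 2,4,6-trichlorobenzoyl chloride (1.4 equiv), Et3N (2 equiv), toluene, rt; then 39, DMAP (2 equiv), toluene, rt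
Reagents that add atoms: 2,4,6-trichlorobenzoyl chloride, O=C(Cl)c1c(Cl)cc(Cl)cc1Cl (in intermediate 40 only)
Why: Yamaguchi esterification, in which DMAP opens the mixed anhydride and the acylpyridinium acylates the only free hydroxyl (C25) with retention at C25.

Step 34
Reactants: 41 C1–C36 seco ester
Product: 43 hexakis-TES macrolactone, via B-alkyl-9-BBN adduct 42 (not isolated)
Conditions: 9-BBN dimer (0.75 equiv), THF, 0 °C to rt, 4 h; the solution is added over 12 h by syringe pump to Pd(OAc)2 (20 mol%), PCy3 (40 mol%), K3PO4·H2O (3 equiv), THF, rt, final concentration about 1 mM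
Reagents that add atoms: 9-borabicyclo[3.3.1]nonane, B1C2CCCC1CCC2 (in intermediate 42 only)
Why: Proposed new method: 9-BBN adds anti-Markovnikov to the only monosubstituted alkene (C14=C15) and places boron on C14, after which zerovalent palladium carrying PCy3 inserts into the primary C13–Br bond by an SN2-type oxidative addition, the base-activated B-alkyl borinate transmetalates, and reductive elimination from the dialkyl divalent palladium forms the C13–C14 bond; the closest known reaction type is the intermolecular alkyl–alkyl Suzuki–Miyaura coupling of primary alkyl bromides bearing β-hydrogens with B-alkyl-9-BBN reagents, together with B-alkyl Suzuki macrocyclisations onto alkenyl iodides. The 26-membered ring closes end to end through a 27-membered palladacycle (a macrocyclisation outside the small-ring exo/endo categories), and slow addition at high dilution favours ring closure over oligomer formation. No stereocentre is formed, and C12 and C16, which flank the new bond, are not involved. The step needs hydroboration only at the vinyl group (secured by the steric demand of 9-BBN towards the seven di- and trisubstituted alkenes), oxidative addition at C13–Br faster than ionisation of the hindered C25 allylic ester (secured by room temperature and the γ-substituted allylic system), and coupling faster than β-hydride elimination towards C12 (secured by the bulky, electron-rich PCy3).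

Step 35
Reactants: 43 hexakis-TES macrolactone
Product: 44 CNP0328768.3 (target)
Conditions: HF·pyridine (excess), pyridine, THF, 0 °C to rt
Reagents that add atoms: none
Why: Fluoride-mediated silyl ether cleavage removes all six TES groups under buffered conditions that should spare the epoxide, the dienoate lactone and the dienes.

**Compound list**

1 | (3R,4R)-hexa-1,5-diene-3,4-diol | C=C[C@@H](O)[C@H](O)C=C | starting material
2 | (3R,4R)-3,4-bis(triethylsilyloxy)hexa-1,5-diene | C=C[C@@H](O[Si](CC)(CC)CC)[C@H](O[Si](CC)(CC)CC)C=C | intermediate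
3 | (2E,4R,5R)-4,5-bis(triethylsilyloxy)hepta-2,6-dienal | O=C/C=C/[C@@H](O[Si](CC)(CC)CC)[C@H](O[Si](CC)(CC)CC)C=C | intermediate
4 | methyl (2E,4E,6R,7R)-6,7-bis(triethylsilyloxy)nona-2,4,8-trienoate | COC(=O)/C=C/C=C/[C@@H](O[Si](CC)(CC)CC)[C@H](O[Si](CC)(CC)CC)C=C | intermediate
5 | methyl (2E,4E,6R,7R,8E)-9-(4,4,5,5-tetramethyl-1,3,2-dioxaborolan-2-yl)-6,7-bis(triethylsilyloxy)nona-2,4,8-trienoate | COC(=O)/C=C/C=C/[C@@H](O[Si](CC)(CC)CC)[C@H](O[Si](CC)(CC)CC)/C=C/B1OC(C)(C)C(C)(C)O1 | intermediate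
6 | methyl (S)-3-bromo-2-methylpropanoate | COC(=O)[C@H](C)CBr | starting material
7 | (S)-3-bromo-2-methylpropanal | O=C[C@H](C)CBr | intermediate
8 | (S)-1,1,4-tribromo-3-methylbut-1-ene | BrC(Br)=C[C@H](C)CBr | intermediate
9 | methyl (2E,4E,6R,7R,8E,10Z,12S)-10,13-dibromo-12-methyl-6,7-bis(triethylsilyloxy)trideca-2,4,8,10-tetraenoate | COC(=O)/C=C/C=C/[C@@H](O[Si](CC)(CC)CC)[C@H](O[Si](CC)(CC)CC)/C=C/C(Br)=C/[C@H](C)CBr | intermediate
10 | methyl (2E,4E,6R,7R,8E,10E,12S)-13-bromo-10,12-dimethyl-6,7-bis(triethylsilyloxy)trideca-2,4,8,10-tetraenoate | COC(=O)/C=C/C=C/[C@@H](O[Si](CC)(CC)CC)[C@H](O[Si](CC)(CC)CC)/C=C/C(C)=C/[C@H](C)CBr | intermediate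
11 | (2E,4E,6R,7R,8E,10E,12S)-13-bromo-10,12-dimethyl-6,7-bis(triethylsilyloxy)trideca-2,4,8,10-tetraenoic acid (C1–C13 acid) | OC(=O)/C=C/C=C/[C@@H](O[Si](CC)(CC)CC)[C@H](O[Si](CC)(CC)CC)/C=C/C(C)=C/[C@H](C)CBr | intermediate
12 | methyl (R)-3-hydroxy-2-methylpropanoate | OC[C@@H](C)C(=O)OC | starting material
13 | methyl (R)-2-methyl-3-(triethylsilyloxy)propanoate | CC[Si](CC)(CC)OC[C@@H](C)C(=O)OC | intermediate
14 | (R)-2-methyl-3-(triethylsilyloxy)propanal | CC[Si](CC)(CC)OC[C@@H](C)C=O | intermediate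
15 | (R)-4-benzyloxazolidin-2-one | O=C1N[C@H](Cc2ccccc2)CO1 | starting material
16 | (R)-4-benzyl-3-(2-methoxyacetyl)oxazolidin-2-one | COCC(=O)N1[C@H](Cc2ccccc2)COC1=O | intermediate
17 | dibutylboron (Z)-enolate of 16 (not isolated) | CO/C=C(\OB(CCCC)CCCC)N1[C@H](Cc2ccccc2)COC1=O | intermediate
18 | (R)-4-benzyl-3-[(2R,3S,4R)-3-hydroxy-2-methoxy-4-methyl-5-(triethylsilyloxy)pentanoyl]oxazolidin-2-one | CC[Si](CC)(CC)OC[C@@H](C)[C@H](O)[C@@H](OC)C(=O)N1[C@H](Cc2ccccc2)COC1=O | intermediate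
19 | (2R,3S,4R)-3-hydroxy-N,2-dimethoxy-N,4-dimethyl-5-(triethylsilyloxy)pentanamide | CC[Si](CC)(CC)OC[C@@H](C)[C@H](O)[C@@H](OC)C(=O)N(C)OC | intermediate
20 | (2R,3S,4R)-N,2-dimethoxy-N,4-dimethyl-3,5-bis(triethylsilyloxy)pentanamide | CC[Si](CC)(CC)OC[C@@H](C)[C@H](O[Si](CC)(CC)CC)[C@@H](OC)C(=O)N(C)OC | intermediate
21 | (2R,3S,4S)-N,2-dimethoxy-N,4-dimethyl-5-oxo-3-(triethylsilyloxy)pentanamide | O=C[C@@H](C)[C@H](O[Si](CC)(CC)CC)[C@@H](OC)C(=O)N(C)OC | intermediate
22 | (2R,3S,4R,5E)-N,2-dimethoxy-N,4,6-trimethyl-7-oxo-3-(triethylsilyloxy)hept-5-enamide | O=C/C(C)=C/[C@@H](C)[C@H](O[Si](CC)(CC)CC)[C@@H](OC)C(=O)N(C)OC | intermediate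
23 | (2R,3S,4R,5E,7E)-N,2-dimethoxy-N,4,6-trimethyl-9-oxo-3-(triethylsilyloxy)nona-5,7-dienamide | O=C/C=C/C(C)=C/[C@@H](C)[C@H](O[Si](CC)(CC)CC)[C@@H](OC)C(=O)N(C)OC | intermediate
24 | (2R,3S,4R,5E,7E,9R,10R)-9-hydroxy-N,2,10-trimethoxy-N,4,6-trimethyl-3-(triethylsilyloxy)dodeca-5,7,11-trienamide | C=C[C@@H](OC)[C@H](O)/C=C/C(C)=C/[C@@H](C)[C@H](O[Si](CC)(CC)CC)[C@@H](OC)C(=O)N(C)OC | intermediate
25 | (2R,3S,4R,5E,7E,9R,10R)-N,2,10-trimethoxy-N,4,6-trimethyl-3,9-bis(triethylsilyloxy)dodeca-5,7,11-trienamide | C=C[C@@H](OC)[C@H](O[Si](CC)(CC)CC)/C=C/C(C)=C/[C@@H](C)[C@H](O[Si](CC)(CC)CC)[C@@H](OC)C(=O)N(C)OC | intermediate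
26 | (2R,3S,4R,5E,7E,9R,10R)-2,10-dimethoxy-4,6-dimethyl-3,9-bis(triethylsilyloxy)dodeca-5,7,11-trienal (C14–C25 aldehyde) | C=C[C@@H](OC)[C@H](O[Si](CC)(CC)CC)/C=C/C(C)=C/[C@@H](C)[C@H](O[Si](CC)(CC)CC)[C@@H](OC)C=O | intermediate
27 | butanal | CCCC=O | starting material
28 | (3S,4S)-3-methoxyhept-1-en-4-ol | C=C[C@H](OC)[C@@H](O)CCC | intermediate
29 | triethyl{[(3S,4S)-3-methoxyhept-1-en-4-yl]oxy}silane | C=C[C@H](OC)[C@@H](O[Si](CC)(CC)CC)CCC | intermediate
30 | (2R,3S)-2-methoxy-3-(triethylsilyloxy)hexanal (not isolated) | O=C[C@H](OC)[C@@H](O[Si](CC)(CC)CC)CCC | intermediate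
31 | ethyl (2E,4S,5S)-4-methoxy-2-methyl-5-(triethylsilyloxy)oct-2-enoate | CCOC(=O)/C(C)=C/[C@H](OC)[C@@H](O[Si](CC)(CC)CC)CCC | intermediate
32 | (2E,4S,5S)-4-methoxy-2-methyl-5-(triethylsilyloxy)oct-2-en-1-ol | OC/C(C)=C/[C@H](OC)[C@@H](O[Si](CC)(CC)CC)CCC | intermediate
33 | [(2R,3R)-3-[(1S,2S)-1-methoxy-2-(triethylsilyloxy)pentyl]-2-methyloxiran-2-yl]methanol | OC[C@@]1(C)O[C@@H]1[C@H](OC)[C@@H](O[Si](CC)(CC)CC)CCC | intermediate
34 | (2S,3R)-3-[(1S,2S)-1-methoxy-2-(triethylsilyloxy)pentyl]-2-methyloxirane-2-carbaldehyde | O=C[C@@]1(C)O[C@@H]1[C@H](OC)[C@@H](O[Si](CC)(CC)CC)CCC | intermediate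
35 | (S)-1-[(2R,3R)-3-[(1S,2S)-1-methoxy-2-(triethylsilyloxy)pentyl]-2-methyloxiran-2-yl]but-3-en-1-ol | C=CC[C@H](O)[C@@]1(C)O[C@@H]1[C@H](OC)[C@@H](O[Si](CC)(CC)CC)CCC | intermediate
36 | triethyl{[(S)-1-[(2S,3R)-3-[(1S,2S)-1-methoxy-2-(triethylsilyloxy)pentyl]-2-methyloxiran-2-yl]but-3-en-1-yl]oxy}silane | C=CC[C@H](O[Si](CC)(CC)CC)[C@@]1(C)O[C@@H]1[C@H](OC)[C@@H](O[Si](CC)(CC)CC)CCC | intermediate
37 | (S)-3-[(2S,3R)-3-[(1S,2S)-1-methoxy-2-(triethylsilyloxy)pentyl]-2-methyloxiran-2-yl]-3-(triethylsilyloxy)propanal | O=CC[C@H](O[Si](CC)(CC)CC)[C@@]1(C)O[C@@H]1[C@H](OC)[C@@H](O[Si](CC)(CC)CC)CCC | intermediate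
38 | triethyl{[(S,E)-4-iodo-1-[(2S,3R)-3-[(1S,2S)-1-methoxy-2-(triethylsilyloxy)pentyl]-2-methyloxiran-2-yl]but-3-en-1-yl]oxy}silane (C26–C36 alkenyl iodide) | I/C=C/C[C@H](O[Si](CC)(CC)CC)[C@@]1(C)O[C@@H]1[C@H](OC)[C@@H](O[Si](CC)(CC)CC)CCC | intermediate
39 | C14–C36 alcohol: 16,24,32-trimethoxy-20,22,30-trimethyl-30,31-epoxy-17,23,29,33-tetrakis(triethylsilyloxy) chain C14–C36 with C14=C15, 18E, 20E, 26E alkenes and free C25 hydroxyl; 16R,17R,22R,23S,24S,25S,29S,30S,31R,32S,33S | C=C[C@@H](OC)[C@H](O[Si](CC)(CC)CC)/C=C/C(C)=C/[C@@H](C)[C@H](O[Si](CC)(CC)CC)[C@@H](OC)[C@@H](O)/C=C/C[C@H](O[Si](CC)(CC)CC)[C@@]1(C)O[C@@H]1[C@H](OC)[C@@H](O[Si](CC)(CC)CC)CCC | intermediate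
40 | mixed anhydride of acid 11 with 2,4,6-trichlorobenzoic acid (not isolated) | O=C(OC(=O)/C=C/C=C/[C@@H](O[Si](CC)(CC)CC)[C@H](O[Si](CC)(CC)CC)/C=C/C(C)=C/[C@H](C)CBr)c1c(Cl)cc(Cl)cc1Cl | intermediate
41 | C1–C36 seco ester: C25 ester of alcohol 39 with acid 11; 6R,7R,12S,16R,17R,22R,23S,24S,25S,29S,30S,31R,32S,33S; 2E,4E,8E,10E,18E,20E,26E | C=C[C@@H](OC)[C@H](O[Si](CC)(CC)CC)/C=C/C(C)=C/[C@@H](C)[C@H](O[Si](CC)(CC)CC)[C@@H](OC)[C@@H](OC(=O)/C=C/C=C/[C@@H](O[Si](CC)(CC)CC)[C@H](O[Si](CC)(CC)CC)/C=C/C(C)=C/[C@H](C)CBr)/C=C/C[C@H](O[Si](CC)(CC)CC)[C@@]1(C)O[C@@H]1[C@H](OC)[C@@H](O[Si](CC)(CC)CC)CCC | intermediate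
42 | B-alkyl-9-BBN adduct of 41 (boron on C14; not isolated) | C1CCC2CCCC1B2CC[C@@H](OC)[C@H](O[Si](CC)(CC)CC)/C=C/C(C)=C/[C@@H](C)[C@H](O[Si](CC)(CC)CC)[C@@H](OC)[C@@H](OC(=O)/C=C/C=C/[C@@H](O[Si](CC)(CC)CC)[C@H](O[Si](CC)(CC)CC)/C=C/C(C)=C/[C@H](C)CBr)/C=C/C[C@H](O[Si](CC)(CC)CC)[C@@]1(C)O[C@@H]1[C@H](OC)[C@@H](O[Si](CC)(CC)CC)CCC | intermediate
43 | hexakis-TES macrolactone: 6,7,17,23,29,33-hexakis(triethylsilyl) ether of the target; 6R,7R,12R,16R,17R,22R,23S,24S,25S,29S,30S,31R,32S,33S | CCC[C@H](O[Si](CC)(CC)CC)[C@@H](OC)[C@H]1O[C@]1(C)[C@@H](O[Si](CC)(CC)CC)C/C=C/[C@@H]1OC(=O)/C=C/C=C/[C@@H](O[Si](CC)(CC)CC)[C@H](O[Si](CC)(CC)CC)/C=C/C(C)=C/[C@H](C)CCC[C@@H](OC)[C@H](O[Si](CC)(CC)CC)/C=C/C(C)=C/[C@@H](C)[C@H](O[Si](CC)(CC)CC)[C@H]1OC | intermediate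
44 | CNP0328768.3: 26-membered macrolactone, 6R,7R,12R,16R,17R,22R,23S,24R,25S,29S,30R,31R,32R,33S; 2E,4E,8E,10E,18E,20E,26E | CCC[C@H](O)[C@@H](OC)[C@H]1O[C@]1(C)[C@@H](O)C/C=C/[C@@H]1OC(=O)/C=C/C=C/[C@@H](O)[C@H](O)/C=C/C(C)=C/[C@H](C)CCC[C@@H](OC)[C@H](O)/C=C/C(C)=C/[C@@H](C)[C@H](O)[C@H]1OC | target

**Count and risks**

Total step count: 35. Longest linear sequence: 15 steps (12 → 13 → 14 → 18 → 19 → 20 → 21 → 22 → 23 → 24 → 25 → 26 → 39 → 41 → 43 → 44; steps 10, 11, 13–21, 32–35).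

Steps most likely to fail:

1. Step 34 (Proposed new method). What may go wrong: intermolecular coupling to oligomers in place of ring closure, β-hydride elimination from the C13 alkylpalladium towards C12, or ionisation of the C25 allylic ester by zerovalent palladium. The fallback uses known chemistry, sets out from alcohol 39 and methyl ester 10, and comes back at 43. Alcohol 39 is treated with 9-BBN (2.5 equiv, THF) to give the doubly borylated species F1 (B-alkyl-9-BBN at C14 and a 9-BBN borinate on the C25 oxygen). This is coupled in the same flask with bromide 10 under intermolecular alkyl–alkyl Suzuki–Miyaura conditions (Pd(OAc)2, PCy3, K3PO4·H2O, THF, rt), and aqueous work-up frees the C25 hydroxyl to give the open-chain C1–C36 hydroxy ester F2. Me3SnOH (1,2-dichloroethane, 70 °C) then gives the seco acid F3, and Shiina macrolactonisation (2-methyl-6-nitrobenzoic anhydride, DMAP, CH2Cl2, rt, slow addition) closes the lactone to 43. In this variant the C13–C14 bond is made between two separate halves and the ring is closed at the C25–O–C1 ester instead.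

2. Step 32. What may go wrong: poor facial selectivity in the addition to the α-methoxy aldehyde, so that both C25 epimers form. The fallback sets out from 39 obtained as an epimer mixture and comes back at 39. Dess–Martin oxidation gives the C25 enone F4, and Zn(BH4)2 (Et2O, −30 °C) reduces it under chelation control through the C24 methoxy oxygen, which should deliver the 24,25-anti alcohol 39.

3. Step 6. What may go wrong: loss of HBr from the β-bromo aldehyde, or racemisation of its α-stereocentre, during the olefination. The fallback sets out from aldehyde 14 (step 11), which has the same spatial arrangement at the methyl-bearing carbon, and comes back at 8. Dibromo-olefination of 14 (CBr4, PPh3, Zn, CH2Cl2, 0 °C) gives the TES-protected dibromoalkene F5, PPTS in MeOH removes the TES group to give alcohol F6, and Appel bromination (CBr4, PPh3, CH2Cl2, 0 °C) gives tribromide 8, so that no β-bromo aldehyde is formed.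

Further compounds

F1 | step 34 | doubly borylated derivative of 39: B-alkyl-9-BBN at C14 and 9-BBN borinate at the C25 oxygen | C1CCC2CCCC1B2CC[C@@H](OC)[C@H](O[Si](CC)(CC)CC)/C=C/C(C)=C/[C@@H](C)[C@H](O[Si](CC)(CC)CC)[C@@H](OC)[C@@H](OB1C2CCCC1CCC2)/C=C/C[C@H](O[Si](CC)(CC)CC)[C@@]1(C)O[C@@H]1[C@H](OC)[C@@H](O[Si](CC)(CC)CC)CCC
F2 | step 34 | open-chain C1–C36 hydroxy methyl ester (C13–C14 bond formed, free C25 hydroxyl, six TES ethers) | COC(=O)/C=C/C=C/[C@@H](O[Si](CC)(CC)CC)[C@H](O[Si](CC)(CC)CC)/C=C/C(C)=C/[C@H](C)CCC[C@@H](OC)[C@H](O[Si](CC)(CC)CC)/C=C/C(C)=C/[C@@H](C)[C@H](O[Si](CC)(CC)CC)[C@@H](OC)[C@@H](O)/C=C/C[C@H](O[Si](CC)(CC)CC)[C@@]1(C)O[C@@H]1[C@H](OC)[C@@H](O[Si](CC)(CC)CC)CCC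
F3 | step 34 | open-chain C1–C36 seco acid (free C25 hydroxyl, six TES ethers) | OC(=O)/C=C/C=C/[C@@H](O[Si](CC)(CC)CC)[C@H](O[Si](CC)(CC)CC)/C=C/C(C)=C/[C@H](C)CCC[C@@H](OC)[C@H](O[Si](CC)(CC)CC)/C=C/C(C)=C/[C@@H](C)[C@H](O[Si](CC)(CC)CC)[C@@H](OC)[C@@H](O)/C=C/C[C@H](O[Si](CC)(CC)CC)[C@@]1(C)O[C@@H]1[C@H](OC)[C@@H](O[Si](CC)(CC)CC)CCC
F4 | step 32 | C25 enone of the C14–C36 fragment | C=C[C@@H](OC)[C@H](O[Si](CC)(CC)CC)/C=C/C(C)=C/[C@@H](C)[C@H](O[Si](CC)(CC)CC)[C@@H](OC)C(=O)/C=C/C[C@H](O[Si](CC)(CC)CC)[C@@]1(C)O[C@@H]1[C@H](OC)[C@@H](O[Si](CC)(CC)CC)CCC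
F5 | step 6 | (S)-[(4,4-dibromo-2-methylbut-3-en-1-yl)oxy]triethylsilane | CC[Si](CC)(CC)OC[C@@H](C)C=C(Br)Br
F6 | step 6 | (S)-4,4-dibromo-2-methylbut-3-en-1-ol | OC[C@@H](C)C=C(Br)Br
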